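## Retrosynthetic overview

Chain numbering used throughout: C1 = carbinol carbon on the oxazole, C2 = CH2, C3 and C4 = diol carbons, C5 = acyloxy carbon, C6 = CH3.

1. Target ⇒ its 3,4-O-isopropylidene derivative; the last step is a mild acid hydrolysis.
2. Key disconnection: the bond from C1 to oxazole C4 of ring A, giving an aldehyde (fragment A, C1–C6 with the ester in place) and 4-iodo-2-(oxazol-5-ylmethyl)oxazole (fragment B). A new catalytic asymmetric Ni/Cr heteroarylation forms this bond and sets C1.
3. Fragment A ⇒ 2-deoxy-L-fucose (supplies C3, C4, C5; its pyranose oxygen singles out O5 for acylation) plus 14-methylpentadecanoic acid, by Wittig ring opening, esterification and ozonolysis.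
4. Fragment B ⇒ 2,4-dibromooxazole plus 5-(chloromethyl)oxazole: a C2-selective Negishi coupling makes the CH2 bridge, then bromide is exchanged for iodide.
5. Rings: ring A (2,4-disubstituted oxazole) and ring B (5-substituted oxazole) are bought intact. The only ring formed is the temporary dioxolane (step 1), opened again in step 8.

Assumption: 2-deoxy-L-fucose, 14-methylpentadecanoic acid, 5-(chloromethyl)-1,3-oxazole and 2,4-dibromo-1,3-oxazole are taken as catalogue compounds, and the (S)-ligand of step 7 is taken as the antipode that gives the (R)-carbinol (if the sense is the opposite, its mirror image is used with no other change).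

## Route

Step 1
Reactants: 1 sugar 2-deoxy-L-fucose (2,6-dideoxy-L-lyxo-hexopyranose; open-chain form (3S,4R,5S)-3,4,5-trihydroxyhexanal)
Product: 2 lactol acetonide 2,6-dideoxy-3,4-O-isopropylidene-L-lyxo-hexopyranose (anomeric mixture)
Conditions: 2-methoxypropene (1.5 equiv), PPTS (5 mol %), DMF, 0 °C → rt; Et3N quench
Reagents that add atoms: 2-methoxypropene, COC(C)=C
Why: Kinetic acid-catalysed acetonation (transacetalisation with an enol ether) takes the cis-3,4-diol of the pyranose, the only pair that can close a five-membered ketal, and leaves the lactol free; no stereocentre is made, since C3, C4 and C5 come from the sugar.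

Step 2
Reactants: 2 lactol acetonide 2,6-dideoxy-3,4-O-isopropylidene-L-lyxo-hexopyranose
Product: 3 alkenol (1S)-1-[(4R,5S)-2,2-dimethyl-5-(prop-2-en-1-yl)-1,3-dioxolan-4-yl]ethan-1-ol
Conditions: Ph3PCH3Br (3.0 equiv), KOtBu (2.8 equiv), THF, 0 °C → rt
Reagents that add atoms: methyltriphenylphosphonium bromide, C[P+](c1ccccc1)(c1ccccc1)c1ccccc1.[Br-]
Why: Wittig methylenation of the open-chain hydroxy-aldehyde tautomer of the lactol (as practised on 2-deoxyribose acetonide) frees O5 as the only hydroxyl and parks C1 as a vinyl group; no stereocentre is touched.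

Step 3
Reactants: 3 alkenol (1S)-1-[(4R,5S)-2,2-dimethyl-5-(prop-2-en-1-yl)-1,3-dioxolan-4-yl]ethan-1-ol; 4 acid 14-methylpentadecanoic acid
Product: 5 alkenyl ester (1S)-1-[(4R,5S)-2,2-dimethyl-5-(prop-2-en-1-yl)-1,3-dioxolan-4-yl]ethyl 14-methylpentadecanoate
Conditions: DCC (1.3 equiv), DMAP (0.2 equiv), CH2Cl2, 0 °C → rt
Reagents that add atoms: none
Why: Steglich esterification of the single free secondary alcohol goes with retention at C5, and the acetonide and the alkene are inert.

Step 4
Reactants: 5 alkenyl ester (1S)-1-[(4R,5S)-2,2-dimethyl-5-(prop-2-en-1-yl)-1,3-dioxolan-4-yl]ethyl 14-methylpentadecanoate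
Product: 7 aldehyde (1S)-1-[(4R,5S)-2,2-dimethyl-5-(2-oxoethyl)-1,3-dioxolan-4-yl]ethyl 14-methylpentadecanoate, via secondary ozonide 6 (not isolated)
Conditions: O3, CH2Cl2, −78 °C; then PPh3 (1.2 equiv), −78 °C → rt; used at once
Reagents that add atoms: ozone, [O-][O+]=O
Why: Ozonolysis with reductive work-up (Criegee mechanism) cuts off the extra carbon and returns the C1 aldehyde under neutral conditions, so the β-alkoxy aldehyde does not eliminate and the ester does not move.

Step 5
Reactants: 8 chloride 5-(chloromethyl)-1,3-oxazole; 9 dibromide 2,4-dibromo-1,3-oxazole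
Product: 11 bromide 4-bromo-2-(1,3-oxazol-5-ylmethyl)-1,3-oxazole, via oxazol-5-ylmethylzinc chloride 10 (not isolated)
Conditions: Zn dust (1.5 equiv), LiCl (1.5 equiv), THF, 25 °C; then 9 (0.8 equiv), Pd(PPh3)4 (5 mol %), THF, 25 °C
Reagents that add atoms: none
Why: LiCl-assisted zinc insertion into the heterobenzylic C–Cl bond is followed by Negishi coupling, in which zerovalent palladium inserts first into the C2–Br bond of 9 (the most electron-poor position, between O and N, as in 2,4-dihalothiazoles), so the C4–Br bond is kept.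

Step 6
Reactants: 11 bromide 4-bromo-2-(1,3-oxazol-5-ylmethyl)-1,3-oxazole
Product: 12 iodide 4-iodo-2-(1,3-oxazol-5-ylmethyl)-1,3-oxazole
Conditions: NaI (2 equiv), CuI (10 mol %), trans-N,N′-dimethylcyclohexane-1,2-diamine (20 mol %), 1,4-dioxane, 110 °C
Reagents that add atoms: sodium iodide, [Na+].[I-]
Why: Copper-catalysed aromatic Finkelstein exchange, driven by precipitation of NaBr from dioxane, gives the iodide needed for fast oxidative addition to nickel; no base is present, so the acidic CH2 and the oxazole C2–H are safe.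

Step 7
Reactants: 7 aldehyde (1S)-1-[(4R,5S)-2,2-dimethyl-5-(2-oxoethyl)-1,3-dioxolan-4-yl]ethyl 14-methylpentadecanoate; 12 iodide 4-iodo-2-(1,3-oxazol-5-ylmethyl)-1,3-oxazole
Product: 13 carbinol (1S)-1-[(4R,5S)-5-{(2R)-2-hydroxy-2-[2-(1,3-oxazol-5-ylmethyl)-1,3-oxazol-4-yl]ethyl}-2,2-dimethyl-1,3-dioxolan-4-yl]ethyl 14-methylpentadecanoate
Conditions: 12 (1.5 equiv), CrCl2 (15 mol %), (S)-4-isopropyl-2-[2-(methanesulfonylamino)-3-methylphenyl]-4,5-dihydro-1,3-oxazole (17 mol %), 1,8-bis(dimethylamino)naphthalene (17 mol %), NiCl2(2,9-dimethyl-1,10-phenanthroline) (3 mol %), Mn powder (2 equiv), Cp2ZrCl2 (1.3 equiv), LiCl (2 equiv), MeCN, rt; aq. potassium sodium tartrate/NaHCO3 work-up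
Reagents that add atoms: none
Why: Proposed new method: a catalytic, ligand-controlled asymmetric Nozaki–Hiyama–Kishi heteroarylation with an oxazol-4-yl iodide, which forms the bond from C1 to oxazole C4 of ring A and sets C1; zerovalent nickel, made from the NiCl2 phenanthroline complex by divalent chromium, inserts into the C4–I bond of 12, the oxazol-4-yl group passes to trivalent chromium carrying the deprotonated oxazoline–sulfonamide ligand, and this σ-heteroaryl chromium species adds to the chromium-bound aldehyde of 7 inside the chiral pocket, where the isopropyl group of the ligand leaves one carbonyl face open, so the (R)-carbinol (hydroxyl syn to the C3 oxygen) forms under catalyst control against the weak 1,3-anti preference of a β-alkoxy aldehyde with no α-substituent; Cp2ZrCl2 takes the N,O-chelating product alkoxide off chromium and Mn returns chromium to the divalent state, so both metals turn over; the medium is not basic, so the ester, the acetonide, the enolisable β-alkoxy aldehyde, the oxazole C2–H and the doubly activated CH2 are left alone; closest known reaction type: the catalytic asymmetric Ni/Cr coupling of alkenyl iodides with aldehydes under oxazoline–sulfonamide control, and the achiral Ni/Cr addition of aryl iodides to aldehydes.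

Step 8
Reactants: 13 carbinol (1S)-1-[(4R,5S)-5-{(2R)-2-hydroxy-2-[2-(1,3-oxazol-5-ylmethyl)-1,3-oxazol-4-yl]ethyl}-2,2-dimethyl-1,3-dioxolan-4-yl]ethyl 14-methylpentadecanoate
Product: 14 target (2S,3S,4S,6R)-3,4,6-trihydroxy-6-[2-(1,3-oxazol-5-ylmethyl)-1,3-oxazol-4-yl]hexan-2-yl 14-methylpentadecanoate
Conditions: AcOH/H2O (4:1), 40 °C; evaporate with toluene, no basic work-up
Reagents that add atoms: none
Why: Acid hydrolysis of the cis-4,5-disubstituted dioxolane (acetonide cleavage) frees the C3/C4 diol without touching a stereocentre, and dilute acetic acid with no basic work-up is chosen because O5→O4 acyl migration is mainly base-catalysed while the oxazoles, the ester and the carbinol tolerate it.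

## Compound list

1 | 2-deoxy-L-fucose (2,6-dideoxy-L-lyxo-hexopyranose, anomeric mixture) | C[C@@H]1OC(O)C[C@H](O)[C@@H]1O | starting material
2 | 2,6-dideoxy-3,4-O-isopropylidene-L-lyxo-hexopyranose (anomeric mixture) | C[C@@H]1OC(O)C[C@@H]2OC(C)(C)O[C@H]12 | intermediate
3 | (1S)-1-[(4R,5S)-2,2-dimethyl-5-(prop-2-en-1-yl)-1,3-dioxolan-4-yl]ethan-1-ol | C[C@H](O)[C@H]1OC(C)(C)O[C@H]1CC=C | intermediate
4 | 14-methylpentadecanoic acid | CC(C)CCCCCCCCCCCCC(=O)O | starting material
5 | (1S)-1-[(4R,5S)-2,2-dimethyl-5-(prop-2-en-1-yl)-1,3-dioxolan-4-yl]ethyl 14-methylpentadecanoate | CC(C)CCCCCCCCCCCCC(=O)O[C@@H](C)[C@H]1OC(C)(C)O[C@H]1CC=C | intermediate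
6 | (1S)-1-[(4R,5S)-2,2-dimethyl-5-(1,2,4-trioxolan-3-ylmethyl)-1,3-dioxolan-4-yl]ethyl 14-methylpentadecanoate (secondary ozonide, both epimers at the trioxolane carbon) | CC(C)CCCCCCCCCCCCC(=O)O[C@@H](C)[C@H]1OC(C)(C)O[C@H]1CC2OCOO2 | intermediate (not isolated)
7 | (1S)-1-[(4R,5S)-2,2-dimethyl-5-(2-oxoethyl)-1,3-dioxolan-4-yl]ethyl 14-methylpentadecanoate | CC(C)CCCCCCCCCCCCC(=O)O[C@@H](C)[C@H]1OC(C)(C)O[C@H]1CC=O | intermediate
8 | 5-(chloromethyl)-1,3-oxazole | ClCc1cnco1 | starting material
9 | 2,4-dibromo-1,3-oxazole | Brc1coc(Br)n1 | starting material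
10 | (1,3-oxazol-5-ylmethyl)zinc chloride | Cl[Zn]Cc1cnco1 | intermediate (not isolated)
11 | 4-bromo-2-(1,3-oxazol-5-ylmethyl)-1,3-oxazole | Brc1coc(Cc2cnco2)n1 | intermediate
12 | 4-iodo-2-(1,3-oxazol-5-ylmethyl)-1,3-oxazole | Ic1coc(Cc2cnco2)n1 | intermediate
13 | (1S)-1-[(4R,5S)-5-{(2R)-2-hydroxy-2-[2-(1,3-oxazol-5-ylmethyl)-1,3-oxazol-4-yl]ethyl}-2,2-dimethyl-1,3-dioxolan-4-yl]ethyl 14-methylpentadecanoate | CC(C)CCCCCCCCCCCCC(=O)O[C@@H](C)[C@H]1OC(C)(C)O[C@H]1C[C@@H](O)c2coc(Cc3cnco3)n2 | intermediate
14 | (2S,3S,4S,6R)-3,4,6-trihydroxy-6-[2-(1,3-oxazol-5-ylmethyl)-1,3-oxazol-4-yl]hexan-2-yl 14-methylpentadecanoate | CC(C)CCCCCCCCCCCCC(=O)O[C@@H](C)[C@@H](O)[C@@H](O)C[C@@H](O)c1coc(Cc2cnco2)n1 | target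

## Step count and risks

Total step count: 8. Longest linear sequence: 6 steps (1, 2, 3, 4, 7, 8 from 2-deoxy-L-fucose); the oxazole branch is steps 5 and 6.

The three steps most likely to fail, in order of risk, are step 7, then step 5, then step 6. They are discussed below in route order.

**Step 5 (C2-selective Negishi coupling).** The risks are coupling at C4 or at both positions, and self-coupling of the heterobenzylic zinc reagent. The fallback reverses the polarity of the two partners. It sets out from 9: bromine–magnesium exchange at C2 (i-PrMgCl·LiCl, THF, −40 °C) gives (4-bromo-1,3-oxazol-2-yl)magnesium chloride F1. This is trapped at once with ZnCl2 as (4-bromo-1,3-oxazol-2-yl)zinc chloride F2, which is cross-coupled with the chloride 8 (Pd(OAc)2, SPhos, THF, 25 °C). The fallback comes back to the route at 11. The regiochemistry is then fixed by the exchange at the most electron-poor carbon and no longer by two competing oxidative additions.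

**Step 6 (copper-catalysed bromide–iodide exchange).** The risk is that oxazole C4 is the least activated position and that the two ring nitrogens hold the copper. The fallback goes through tin. It sets out from 11: Pd(PPh3)4 and Me3SnSnMe3 (toluene, 100 °C) give 2-(1,3-oxazol-5-ylmethyl)-4-(trimethylstannyl)-1,3-oxazole F3. Iododestannylation (I2, CH2Cl2, 0 °C) comes back to the route at 12.

**Step 7 (the new coupling).** The risks are no turnover, because the product alkoxide chelates chromium through N and O, and catalyst control too weak to beat the 1,3-anti bias. The fallback uses known chemistry and sets C1 by reduction instead of by C–C bond formation. It sets out from 7 and 12: the achiral stoichiometric Ni/Cr coupling (CrCl2 4 equiv, NiCl2 1 mol %, DMSO, rt) gives the C1-epimeric carbinols (1S)-1-[(4R,5S)-5-{(2RS)-2-hydroxy-2-[2-(1,3-oxazol-5-ylmethyl)-1,3-oxazol-4-yl]ethyl}-2,2-dimethyl-1,3-dioxolan-4-yl]ethyl 14-methylpentadecanoate F4. Dess–Martin periodinane (NaHCO3, CH2Cl2, 0 °C) gives the ketone (1S)-1-[(4R,5S)-2,2-dimethyl-5-{2-oxo-2-[2-(1,3-oxazol-5-ylmethyl)-1,3-oxazol-4-yl]ethyl}-1,3-dioxolan-4-yl]ethyl 14-methylpentadecanoate F5. Noyori asymmetric transfer hydrogenation (RuCl(p-cymene)[(R,R)-TsDPEN] 2 mol %, HCO2H/Et3N 5:2, rt) then reduces the heteroaryl ketone under catalyst control to the (R)-carbinol, by analogy with acetophenone, and comes back to the route at 13.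

## Further compounds

F1 | step 5 | (4-bromo-1,3-oxazol-2-yl)magnesium chloride | Cl[Mg]c1nc(Br)co1
F2 | step 5 | (4-bromo-1,3-oxazol-2-yl)zinc chloride | Cl[Zn]c1nc(Br)co1
F3 | step 6 | 2-(1,3-oxazol-5-ylmethyl)-4-(trimethylstannyl)-1,3-oxazole | C[Sn](C)(C)c1coc(Cc2cnco2)n1
F4 | step 7 | (1S)-1-[(4R,5S)-5-{(2RS)-2-hydroxy-2-[2-(1,3-oxazol-5-ylmethyl)-1,3-oxazol-4-yl]ethyl}-2,2-dimethyl-1,3-dioxolan-4-yl]ethyl 14-methylpentadecanoate (13 plus its carbinol epimer) | CC(C)CCCCCCCCCCCCC(=O)O[C@@H](C)[C@H]1OC(C)(C)O[C@H]1CC(O)c2coc(Cc3cnco3)n2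
F5 | step 7 | (1S)-1-[(4R,5S)-2,2-dimethyl-5-{2-oxo-2-[2-(1,3-oxazol-5-ylmethyl)-1,3-oxazol-4-yl]ethyl}-1,3-dioxolan-4-yl]ethyl 14-methylpentadecanoate | CC(C)CCCCCCCCCCCCC(=O)O[C@@H](C)[C@H]1OC(C)(C)O[C@H]1CC(=O)c2coc(Cc3cnco3)n2
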